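**Retrosynthetic overview**

- Feature: ring A (C4a, C5, C6, C7, C8, C8a) carries oxygen on C5, C7 and C8a, the alternating pattern of a folded polyketide, and the prenylated C6 sits between the two hydroxylated carbons. C7 and C6 with its prenyl chain are therefore read as the carbonyl and α-carbon of a 5-methylhex-4-enoyl unit, C8 as a pyranone 2-methyl group and C5 as a pyranone 3-ester carbon.
- Key disconnection: C7–C8 (lateral Claisen acylation) and C5–C6 (Dieckmann closure with aromatisation), leading back to methyl 2-methyl-4-oxo-5-(2,3,4-trimethoxyphenyl)-4H-pyran-3-carboxylate and ethyl 5-methylhex-4-enoate.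
- Pyranone (ring C): from the C-acylation product of methyl acetoacetate with (2,3,4-trimethoxyphenyl)acetyl chloride, plus one carbon from DMF-DMA. The hexenoate comes from a Johnson–Claisen rearrangement of 2-methylbut-3-en-2-ol.
- Ring order: ring B is bought with the arylacetic acid, ring C is closed in step 3, ring A is closed last in step 5.

Key step: step 5

Remark: the target has no stereocentre and no stereogenic double bond (the alkene carries two identical methyl groups), so it is achiral and no enantiocontrol is needed.

**Route**

Step 1
Reactants: 1 (2,3,4-trimethoxyphenyl)acetic acid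
Product: 2 (2,3,4-trimethoxyphenyl)acetyl chloride
Conditions: (COCl)2 (1.2 equiv), DMF (cat.), CH2Cl2, 0 °C → rt; concentrate and use crude
Reagents that add atoms: oxalyl chloride, O=C(Cl)C(=O)Cl
Why: Standard acid chloride formation with oxalyl chloride and catalytic DMF (Vilsmeier-type activation), which the electron-rich arene and its methyl ethers should tolerate at or below room temperature.

Step 2
Reactants: 2 (2,3,4-trimethoxyphenyl)acetyl chloride; 3 methyl acetoacetate
Product: 4 methyl 2-acetyl-3-oxo-4-(2,3,4-trimethoxyphenyl)butanoate
Conditions: MgCl2 (1.0 equiv), pyridine (2.0 equiv), CH2Cl2, 0 °C → rt; cold dilute HCl work-up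
Reagents that add atoms: none
Why: Magnesium-mediated C-acylation of a β-keto ester (soft enolisation with MgCl2/pyridine), in which the chelated magnesium enolate of 3 is acylated on carbon and the more acidic tricarbonyl product stays bound as its chelate, so that O-acylation and a second acylation are suppressed.

Step 3
Reactants: 4 methyl 2-acetyl-3-oxo-4-(2,3,4-trimethoxyphenyl)butanoate
Product: 6 methyl 2-methyl-4-oxo-5-(2,3,4-trimethoxyphenyl)-4H-pyran-3-carboxylate, via enaminone 5 (not isolated)
Conditions: Me2NCH(OMe)2 (1.5 equiv), PhMe, 70 °C; then AcOH, 80 °C
Reagents that add atoms: N,N-dimethylformamide dimethyl acetal (DMF-DMA), COC(OC)N(C)C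
Why: Aminomethylenation of an enolised 2-acyl-1,3-dicarbonyl compound with DMF-DMA should take place at the benzylic methylene next to the ketone (more acidic and more reactive than the acetyl methyl, as with arylacetones and deoxybenzoins), and the enol oxygen of the acetyl group then adds to the enaminone carbon and expels dimethylamine (6-endo addition–elimination) to close the 4-pyranone, the same sequence that turns 2-acylcyclohexane-1,3-diones and 3-acetyl-4-hydroxycoumarins into fused 4-pyranones.

Step 4
Reactants: 7 2-methylbut-3-en-2-ol; 8 triethyl orthoacetate
Product: 10 ethyl 5-methylhex-4-enoate, via ketene acetal 9 (not isolated)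
Conditions: 8 (4 equiv), EtCO2H (cat.), 140 °C, EtOH distilled off
Reagents that add atoms: none
Why: Johnson–Claisen rearrangement, in which acid-catalysed exchange gives the mixed ketene acetal 9 and its [3,3]-sigmatropic shift delivers the γ,δ-unsaturated ester with a gem-dimethyl alkene, so that no alkene geometry arises.

Step 5
Reactants: 6 methyl 2-methyl-4-oxo-5-(2,3,4-trimethoxyphenyl)-4H-pyran-3-carboxylate; 10 ethyl 5-methylhex-4-enoate
Product: 12 5,7-dihydroxy-6-(3-methylbut-2-enyl)-3-(2,3,4-trimethoxyphenyl)-4H-chromen-4-one (the target), via keto ester 11 (not isolated)
Conditions: LDA (commercial solution, 1.1 equiv), THF, −78 °C; 10 (1.5 equiv), −78 → −20 °C; LDA (2.2 equiv), −78 °C → rt; cold 1 M HCl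
Reagents that add atoms: none
Why: Proposed new method: the first portion of LDA removes a proton from the 2-methyl group of 6, which is acidified through the C2=C3 double bond by both the C4 ketone and the C3 ester, and the extended enolate should attack the carbonyl of ester 10 with its terminal carbon in a Claisen acylation (new C8–C7 bond of the chromone) to give 11, held as its stabilised enolate. The second portion of LDA should deprotonate the α′ methylene of 11, the carbon that carries the prenyl chain, and this more reactive carbanion should add to the ester carbonyl on the neighbouring ring carbon in a 6-exo-trig Dieckmann closure (new C6–C5 bond), after which loss of methoxide and two enolisations give the aromatic 5,7-diolate of ring A; no stereocentre is formed. The closest known reaction types are the lateral metalation and acylation of 2-methyl-4-pyranones and 2-methylchromones, the Claisen–Dieckmann benzannulation of o-toluate anions to naphthalene-1,3-diols and the Claisen cyclisation of polyketo esters to acylphloroglucinols; the one-pot union on a pyranone ester is the untested part. Regiochemistry needs no control, because attack of the α′ carbon on the ring ester is the only closure that gives a six-membered ring, so that the prenyl group can only end up on C6 between the two hydroxyl groups and never on C8. Carbon over oxygen acylation in the closure is secured thermodynamically, since an enol lactone from O-attack is reopened by the alkoxide present while the C-acylated product leaves the equilibrium by aromatisation. Staged addition of the base keeps free amide away from the enolisable ester, the isolated trisubstituted alkene and the aryl methyl ethers are inert to amide base, and the cold dilute acid quench is chosen so that the prenyl group does not cyclise onto a neighbouring phenol.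

**Compound list**

1 | (2,3,4-trimethoxyphenyl)acetic acid | COc1ccc(CC(=O)O)c(OC)c1OC | starting material
2 | (2,3,4-trimethoxyphenyl)acetyl chloride | COc1ccc(CC(=O)Cl)c(OC)c1OC | intermediate
3 | methyl acetoacetate | COC(=O)CC(C)=O | starting material
4 | methyl 2-acetyl-3-oxo-4-(2,3,4-trimethoxyphenyl)butanoate (drawn as the triketo tautomer; largely enolised) | COC(=O)C(C(C)=O)C(=O)Cc1ccc(OC)c(OC)c1OC | intermediate
5 | methyl 2-acetyl-5-(dimethylamino)-3-oxo-4-(2,3,4-trimethoxyphenyl)pent-4-enoate (enaminone; alkene geometry not fixed and immaterial) | COC(=O)C(C(C)=O)C(=O)C(=CN(C)C)c1ccc(OC)c(OC)c1OC | intermediate (not isolated)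
6 | methyl 2-methyl-4-oxo-5-(2,3,4-trimethoxyphenyl)-4H-pyran-3-carboxylate | COC(=O)c1c(C)occ(-c2ccc(OC)c(OC)c2OC)c1=O | intermediate
7 | 2-methylbut-3-en-2-ol | C=CC(C)(C)O | starting material
8 | triethyl orthoacetate | CCOC(C)(OCC)OCC | starting material
9 | 3-[(1-ethoxyethenyl)oxy]-3-methylbut-1-ene (mixed ketene acetal) | C=C(OCC)OC(C)(C)C=C | intermediate (not isolated)
10 | ethyl 5-methylhex-4-enoate | CCOC(=O)CCC=C(C)C | intermediate
11 | methyl 2-(6-methyl-2-oxohept-5-en-1-yl)-4-oxo-5-(2,3,4-trimethoxyphenyl)-4H-pyran-3-carboxylate | COC(=O)c1c(CC(=O)CCC=C(C)C)occ(-c2ccc(OC)c(OC)c2OC)c1=O | intermediate (not isolated)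
12 | 5,7-dihydroxy-6-(3-methylbut-2-enyl)-3-(2,3,4-trimethoxyphenyl)-4H-chromen-4-one | COc1ccc(-c2coc3cc(O)c(CC=C(C)C)c(O)c3c2=O)c(OC)c1OC | target

**Step count**

Total: 5 steps. Longest linear sequence: 4 steps (steps 1, 2, 3 and 5); step 4 is a one-step branch.

**Steps most likely to fail**

1. Step 5 (proposed new method). Proton transfer from the enolisable ester, or from pyranone regenerated during the acylation, may quench the extended enolate faster than it is acylated, so that ester self-condensation and recovered pyranone dominate. The stabilised monoanion of the keto ester may also resist the second deprotonation and ring closure, and alkoxide may add to the unsubstituted ring carbon next to the pyranone oxygen and open ring C. The fallback uses known chemistry in two separate operations and sets out from 10 and 6. Ester 10 is converted with N,O-dimethylhydroxylamine hydrochloride and i-PrMgCl (THF, −20 °C) into the Weinreb amide N-methoxy-N,5-dimethylhex-4-enamide F1. Pyranone 6 is laterally lithiated with LiHMDS (THF, −78 °C) and added to F1, whose chelated tetrahedral adduct releases no acidic ketone before work-up, so that the base is not consumed by the product. The fallback comes back to the route at 11, which is now isolated. Ring A is then closed in a separate step with NaH or LDA (2.2 equiv) in THF, a Claisen-type cyclisation of the kind known for 2-(2-oxoalkyl)benzoates giving naphthalene-1,3-diols, to give 12.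

2. Step 3. Condensation of DMF-DMA may occur at the acetyl methyl instead of the benzylic methylene, the reagent may transfer a methyl group to the acidic enol, or an acyl group may be lost by retro-Claisen cleavage. The fallback brings in the aryl ring by cross-coupling and sets out from 3. C-acetylation of 3 (AcCl, MgCl2, pyridine, CH2Cl2) gives methyl 2-acetyl-3-oxobutanoate F2, whose two acyl groups are identical, so aminomethylenation has a single outcome. DMF-DMA (PhMe, 60 °C) gives the enaminone methyl 2-acetyl-5-(dimethylamino)-3-oxopent-4-enoate F3, which is treated before any acid is added with I2 in CHCl3. α-Iodination and cyclisation, in the manner of the 3-iodochromone synthesis from enaminones, should give methyl 5-iodo-2-methyl-4-oxo-4H-pyran-3-carboxylate F4. Suzuki–Miyaura coupling of F4 with commercial (2,3,4-trimethoxyphenyl)boronic acid (Pd(dppf)Cl2, K3PO4, dioxane, 80 °C) comes back to the route at 6.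

3. Step 2. The arylacetyl chloride may form a ketene under amine base, O-acylation may compete, or the tricarbonyl product may lose its acetyl group on work-up. The fallback reverses the order of the two acylations and sets out from 2. Acylation of Meldrum's acid with 2 (pyridine, CH2Cl2, 0 °C) gives 5-[1-hydroxy-2-(2,3,4-trimethoxyphenyl)ethylidene]-2,2-dimethyl-1,3-dioxane-4,6-dione F5. Methanolysis (MeOH, reflux) gives methyl 3-oxo-4-(2,3,4-trimethoxyphenyl)butanoate F6. Its magnesium enolate is C-acetylated at the central carbon with acetyl chloride (MgCl2, pyridine, CH2Cl2), which comes back to the route at 4.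

**Further compounds**

F1 | step 5 | N-methoxy-N,5-dimethylhex-4-enamide | CON(C)C(=O)CCC=C(C)C
F2 | step 3 | methyl 2-acetyl-3-oxobutanoate | COC(=O)C(C(C)=O)C(C)=O
F3 | step 3 | methyl (E)-2-acetyl-5-(dimethylamino)-3-oxopent-4-enoate | COC(=O)C(C(C)=O)C(=O)/C=C/N(C)C
F4 | step 3 | methyl 5-iodo-2-methyl-4-oxo-4H-pyran-3-carboxylate | COC(=O)c1c(C)occ(I)c1=O
F5 | step 2 | 5-[1-hydroxy-2-(2,3,4-trimethoxyphenyl)ethylidene]-2,2-dimethyl-1,3-dioxane-4,6-dione | CC1(C)OC(=O)C(=C(O)Cc2ccc(OC)c(OC)c2OC)C(=O)O1
F6 | step 2 | methyl 3-oxo-4-(2,3,4-trimethoxyphenyl)butanoate | COC(=O)CC(=O)Cc1ccc(OC)c(OC)c1OC
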